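## Analysis of the target

The target 37 joins C2 of a 2,3,4-trisubstituted oxolane to C5' of a 2-aryl-3-(hydroxymethyl)-7-methoxy-2,3-dihydro-1-benzofuran. Locants used here: oxolane O1, C2 (aryl-bearing), C3 (CH2OH), C4 (tertiary carbinol), C5 (ring CH2); C7'' is the benzylic CH2 on C4; the dihydrobenzofuran carries O1', C2', C3' and the benzo ring B; ring A is the guaiacyl group on C2', ring C the guaiacyl group on C7''. There are five stereocentres: C2' (R) and C3' (R) hold ring A and the hydroxymethyl group cis; C2 (R), C3 (R) and C4 (S) put the C2 aryl group, the C3 hydroxymethyl group and the C4 benzyl group on one face of the oxolane and the tertiary hydroxyl on the other. The two clusters are separated by the flat ring B, so neither can induce the other and absolute configuration has to be brought in twice by reagent control. Sensitive points are the two free guaiacyl phenols and the two benzylic C–O bonds C2'–O1' and C2–O1, each para to an oxygen donor: acid ionises them, and once the ring A phenol is free, base can open C2'–O1' through a quinone methide; either event turns a cis arrangement into the more stable trans one. The difficulty is therefore that both the cis-dihydrobenzofuran and the 2,3-cis oxolane are the less stable diastereomers and must be made and carried under kinetic control. The strategy rests on the O1'–C2' bond: it is an aryl ether to a benzylic carbon, so the ring B phenol can form it by backside displacement, and the cis ring then maps onto a syn aldol pair (C3' and the C2' carbinol) in which C2' is inverted on closure.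

## Retrosynthetic reasoning

37 is traced back to its bis(benzyl ether) 36 and then to the bis(silyl ether) 35. The phenols are unmasked last and by hydrogenolysis, because this is neutral and never produces a phenoxide para to C2'. The silyl groups are removed one step earlier, while both phenols are still capped.

In 35 the O1–C5 bond is cut, leading through the primary sulfonate 34 to the triol 33 and, by reduction, to the α-hydroxy lactone 32. The cut is made at C5 and not at C2: closing at the benzylic C2 would need substitution at a cation-prone carbon and would deliver the trans 2,3-relationship. Closing at C5 leaves the C2–O and C4–O bonds untouched, so the forward reaction only has to sulfonylate the primary hydroxyl selectively and let the C2 oxygen displace it.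

In 32 the C7''–aryl bond to ring C and the C4–O bond are cut together. This gives the α-methylene lactone 28 and the aryl bromide 29, which enters as its Grignard reagent 30. The conjugate addition produces the enolate 31, and the oxygen electrophile must then approach C4 from the face opposite the cis C2-aryl and C3-silyloxymethyl groups; both shield the same face, which is what makes this the right place to form the quaternary centre.

Lactone 28 is cut at C2–C3 (and at the lactone C–O bond) into aldehyde 21 and the ester-bearing allylboronate 26. A closed chair transition state translates the geometry of 26 into the syn (hence cis) relationship. Because the stereocentres of 21 are remote, a chiral catalyst has to choose the aldehyde face. Boronate 26 goes back to the acetate 25, the adduct 24 and the two commercial components 22 and 23.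

Aldehyde 21 comes from bromide 19 through the aryllithium 20 (C5'–CHO bond). Bromide 19 is the benzyl ether of phenol 18, which is released from the methanesulfonate 17. The sulfonate is needed for the ring closure but cannot accompany an organolithium; it is exchanged at this point, by a cleavage that runs at low temperature so the freed phenoxide cannot open the cis ring.

In 17 the O1'–C2' bond is cut, giving the phenol diol monosilyl ether 15; the forward reaction passes through the alkoxyphosphonium phenoxide 16. This is the key disconnection: it turns the contra-thermodynamic cis ring into an open-chain syn pair whose two centres can be set by an auxiliary, provided the closure is a clean inversion.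

Phenol 15 goes back through the allyl ether 14 and the diol 13 to the aldol adduct 12. Cutting the C2'–C3' bond of 12 gives the arylacetyl imide 8 (as its boron enolate 11) and the sulfonylated aldehyde 10, made from vanillin 9. Imide 8 comes from the acid 5 and the auxiliary 6 through the mixed anhydride 7. Acid 5 is the one-carbon homologue of aldehyde 2 (through enol ether 3 and aldehyde 4), and 2 is the allyl ether of the commercial bromo-salicylaldehyde 1.

## Alternatives that were turned down

Alternative 1: This plan makes the C7''–aryl and C4–O bonds the centre of the synthesis. An aryl Grignard reagent under copper catalysis adds to the exocyclic methylene of the cis α-methylene lactone A1, and the enolate is hydroxylated in the same flask to give the α-hydroxy-α-benzyl lactone A2. In its favour: the quaternary carbinol and the ring C attachment are made in one operation, ring C arrives late, and the two cis substituents make the facial outcome at C4 easy to predict. Against it as the governing idea: C4 is the stereocentre that is easiest to control, and A1 already contains the cis-dihydrobenzofuran, so the plan says nothing on how the hard element is obtained. On the construction of C4 it is as strong as anything available, and the route below uses exactly this operation as step 18 (A1 and A2 are identical with 28 and 32). What the chosen strategy adds is a stereospecific answer to C2'/C3'.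

Alternative 2: Here the C2'–C3' bond is formed last. A chiral dirhodium tetracarboxylate of the N-phthaloyl-tert-leucinate type decomposes the aryl diazoacetate A3, and the carbenoid inserts into the benzylic O–CH2 bond of the neighbouring ring A benzyl ether to give the cis-dihydrobenzofuran-3-carboxylate A4. In its favour: 1,5 C–H insertion of this kind is known to be cis-selective and enantioselective under catalyst control, it makes C2' and C3' in one catalytic step, and it is the more convergent and shorter way to the dihydrobenzofuran; on these points it is stronger than the chosen route. Against it for this target: A3 carries the complete oxolane, with other activated C–H bonds (the benzylic C2–H next to oxygen, C5–H2, the silyloxymethyl CH2) and three electron-rich arenes competing for the carbenoid. The catalyst must also override three remote stereocentres, and a wrong-configured product would be a hard-to-separate diastereomer. The product holds C3' as an enolisable ester α to an aryl ring, so cis-to-trans epimerisation threatens until the ester is reduced. The chosen strategy offers in its place an auxiliary-derived configuration with C3' at the non-enolisable CH2O level from the start, a closure whose stereochemical course is dictated by mechanism, and a test of the risky step on simple material early in the sequence.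

Alternative 3: This plan cuts the C3'–C3a' bond by way of a six-membered ketone. Irradiation of the 3-diazoflavanone A5 in an alcohol solvent triggers a Wolff rearrangement in which the aryl carbon migrates from the carbonyl carbon to C3, and the ketene is captured as the methyl ester A6. In its favour: flavanones are cheap to assemble, the bromide stage is reached in fewer steps and without protecting-group exchange (stronger on step economy), and the migration itself leaves C2 untouched. Against it: a flavanone with a para-alkoxyaryl group at C2 racemises by retro-oxa-Michael opening under the basic conditions of diazo transfer. The C3' configuration is decided only when the ketene-derived enol is protonated, which is not stereospecific, and the cis ester epimerises readily. The aryl bromide is also photolabile, and the ester again needs reduction. The chosen strategy sets both centres by processes with a fixed stereochemical course (chair aldol, backside displacement) and never passes through an enolisable C3'.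

Key step: step 10

Abbreviations: TBS = tert-butyldimethylsilyl; Bn = benzyl; Ms = methanesulfonyl; Ts = p-toluenesulfonyl; pin = pinacolato; DIAD = diisopropyl azodicarboxylate; LDA = lithium diisopropylamide; DBF = (2R,3R)-2-[4-(benzyloxy)-3-methoxyphenyl]-3-{[(TBS)oxy]methyl}-7-methoxy-2,3-dihydro-1-benzofuran-5-yl. Systematic names of lactones and oxolanes use IUPAC locants, in which target C2, C3, C4 appear as C5, C4, C3. Compounds 1, 6, 9, 22, 23 and 29 are taken as commercial.

Assumption: the (R)-configured phosphoric acid of step 17 is taken to deliver the allyl group to the Re face of the aryl aldehyde, as it does in allyl- and crotylboration of benzaldehyde; should the sense be opposite with this boronate, the (S)-acid is used.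

## Route

Step 1
Reactants: 1 5-bromo-2-hydroxy-3-methoxybenzaldehyde
Product: 2 5-bromo-3-methoxy-2-(prop-2-en-1-yloxy)benzaldehyde
Conditions: allyl bromide, K2CO3, DMF, rt
Reagents that add atoms: allyl bromide, C=CCBr
Why: Williamson etherification of an acidic salicylaldehyde-type phenol; the allyl ether survives ylide, chlorite, boron enolate and borohydride and is later removed by zerovalent palladium without touching silyl ether, sulfonate or aryl bromide.

Step 2
Reactants: 2 5-bromo-3-methoxy-2-(prop-2-en-1-yloxy)benzaldehyde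
Product: 3 5-bromo-1-methoxy-3-(2-methoxyethenyl)-2-(prop-2-en-1-yloxy)benzene (E/Z mixture)
Conditions: Ph3P(CH2OMe)Cl, KOt-Bu, THF, 0 °C → rt
Reagents that add atoms: (methoxymethyl)triphenylphosphonium chloride, COC[P+](c1ccccc1)(c1ccccc1)c1ccccc1.[Cl-]
Why: Wittig methoxymethylenation of a non-enolisable aryl aldehyde; the alkene geometry is irrelevant because both isomers hydrolyse to the same aldehyde.

Step 3
Reactants: 3 5-bromo-1-methoxy-3-(2-methoxyethenyl)-2-(prop-2-en-1-yloxy)benzene
Product: 5 2-[5-bromo-3-methoxy-2-(prop-2-en-1-yloxy)phenyl]acetic acid, via arylacetaldehyde 4 (not isolated)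
Conditions: 2 M HCl, THF, rt; extractive work-up; then NaClO2, NaH2PO4, 2-methylbut-2-ene, t-BuOH/H2O, 0 °C → rt
Reagents that add atoms: water, O; sodium chlorite, [Na+].[O-]Cl=O
Why: Acid hydrolysis of the enol ether gives the homologated arylacetaldehyde, which is oxidised crude by Pinnick (Lindgren–Kraus) chlorite oxidation; the alkene scavenger protects the allyl ether and the electron-rich ring from hypochlorite.

Step 4
Reactants: 5 2-[5-bromo-3-methoxy-2-(prop-2-en-1-yloxy)phenyl]acetic acid; 6 (4S)-4-benzyl-1,3-oxazolidin-2-one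
Product: 8 (4S)-4-benzyl-3-{[5-bromo-3-methoxy-2-(prop-2-en-1-yloxy)phenyl]acetyl}-1,3-oxazolidin-2-one, via mixed pivalic anhydride 7 (not isolated)
Conditions: t-BuCOCl, Et3N, THF, −20 °C; then 6, LiCl, −20 °C → rt
Reagents that add atoms: pivaloyl chloride, CC(C)(C)C(Cl)=O (its acyl group is present in 7 only)
Why: N-acylation of the oxazolidinone through the mixed pivalic anhydride with LiCl activation, a standard way to load arylacetic acids without strong base.

Step 5
Reactants: 9 vanillin (4-hydroxy-3-methoxybenzaldehyde)
Product: 10 4-formyl-2-methoxyphenyl methanesulfonate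
Conditions: MsCl, Et3N, CH2Cl2, 0 °C
Reagents that add atoms: methanesulfonyl chloride, CS(Cl)(=O)=O
Why: Sulfonylation of the phenol; the mesylate turns the para oxygen of ring A from a donor into an acceptor for the later ring closure and, unlike an arenesulfonate, can be taken off again at −78 °C.

Step 6
Reactants: 8 (4S)-4-benzyl-3-{[5-bromo-3-methoxy-2-(prop-2-en-1-yloxy)phenyl]acetyl}-1,3-oxazolidin-2-one; 10 4-formyl-2-methoxyphenyl methanesulfonate
Product: 12 (4S)-4-benzyl-3-{(2S,3S)-2-[5-bromo-3-methoxy-2-(prop-2-en-1-yloxy)phenyl]-3-hydroxy-3-[3-methoxy-4-(methanesulfonyloxy)phenyl]propanoyl}-1,3-oxazolidin-2-one, via dibutylboron Z-enolate 11 (not isolated)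
Conditions: n-Bu2BOTf, i-Pr2NEt, CH2Cl2, 0 °C; then 10, −78 → 0 °C; pH 7 buffer, MeOH, 30% H2O2, 0 °C
Reagents that add atoms: dibutylboron trifluoromethanesulfonate, CCCCB(CCCC)OS(=O)(=O)C(F)(F)F (boron is present in 11 only)
Why: Evans syn-aldol: the Z-boron enolate reacts through a closed Zimmerman–Traxler chair on the face away from the benzyl group of the (S)-auxiliary, setting the future C3' and the C2' carbinol as the (2S,3S) syn pair; the electron-poor aldehyde is a good acceptor.

Step 7
Reactants: 12 the syn-aldol adduct
Product: 13 4-{(1S,2R)-2-[5-bromo-3-methoxy-2-(prop-2-en-1-yloxy)phenyl]-1,3-dihydroxypropyl}-2-methoxyphenyl methanesulfonate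
Conditions: LiBH4, MeOH (1 equiv), THF, 0 °C
Reagents that add atoms: none
Why: Reductive cleavage of the N-acyl oxazolidinone gives the 1,3-diol directly and returns the auxiliary; cold, brief conditions keep the doubly benzylic α-carbon from epimerising by retro-aldol, and aryl bromide, allyl ether and aryl mesylate are inert to borohydride.

Step 8
Reactants: 13 the 1,3-diol
Product: 14 4-{(1S,2R)-2-[5-bromo-3-methoxy-2-(prop-2-en-1-yloxy)phenyl]-3-[(TBS)oxy]-1-hydroxypropyl}-2-methoxyphenyl methanesulfonate
Conditions: TBSCl, imidazole, CH2Cl2, 0 °C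
Reagents that add atoms: tert-butyldimethylsilyl chloride, CC(C)(C)[Si](C)(C)Cl
Why: Selective silylation of the primary over the hindered secondary benzylic hydroxyl; the primary oxygen must be blocked because it would otherwise be activated first and close the isomeric five-membered ether.

Step 9
Reactants: 14 the allyl ether
Product: 15 4-{(1S,2R)-2-(5-bromo-2-hydroxy-3-methoxyphenyl)-3-[(TBS)oxy]-1-hydroxypropyl}-2-methoxyphenyl methanesulfonate
Conditions: Pd(PPh3)4 (5 mol %), morpholine, THF, rt
Reagents that add atoms: none
Why: Tsuji–Trost deallylation: zerovalent palladium ionises the aryl allyl ether and morpholine captures the allyl fragment; oxidative addition into the electron-rich aryl bromide is slow at room temperature with triphenylphosphine ligands.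

Step 10
Reactants: 15 the syn phenol diol monosilyl ether
Product: 17 4-[(2R,3R)-5-bromo-3-{[(TBS)oxy]methyl}-7-methoxy-2,3-dihydro-1-benzofuran-2-yl]-2-methoxyphenyl methanesulfonate, via alkoxyphosphonium phenoxide 16 (not isolated)
Conditions: PPh3, DIAD (slow addition), THF, 0 °C → rt
Reagents that add atoms: triphenylphosphine, c1ccc(cc1)P(c1ccccc1)c1ccccc1 (phosphorus is present in 16 only)
Why: PPh3 and DIAD form a betaine that deprotonates the ring B phenol and transfers phosphorus to the only free alcohol, the C2' hydroxyl, giving the alkoxyphosphonium phenoxide 16; the phenoxide then expels Ph3P=O from the rear and forms the O1'–C2' bond. The closest known reaction type is the intramolecular Mitsunobu etherification of phenols with secondary benzylic alcohols, which closes 2-aryl-2,3-dihydrobenzofurans with inversion. The ring closes in the 5-exo-tet mode, with nucleophile, carbon and leaving group collinear. C2' is the one stereocentre formed anew: its (R) configuration follows from inversion of the (S) carbinol set by the auxiliary-controlled aldol, while C3' (R) is carried through unchanged, so the syn pair becomes the cis ring. The step needs SN2 displacement to win over ionisation of the benzylic C–O bond, which would lead to the more stable trans ring, and over E2 loss of the benzylic C3'–H, which would lead to a stilbene. The para-methanesulfonyloxy group makes ring A electron-poor and so disfavours the cation, the phenoxide is held within reach so that substitution is fast at 0 °C, and the primary hydroxyl is silylated so that no other alcohol can be activated. Slow addition of the azodicarboxylate keeps the concentration of free betaine, the base responsible for elimination, low.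

Step 11
Reactants: 17 the cis-dihydrobenzofuran mesylate
Product: 18 4-[(2R,3R)-5-bromo-3-{[(TBS)oxy]methyl}-7-methoxy-2,3-dihydro-1-benzofuran-2-yl]-2-methoxyphenol
Conditions: LDA (2.2 equiv), THF, −78 °C; AcOH, −78 °C
Reagents that add atoms: none
Why: E1cB cleavage of the aryl methanesulfonate: the amide base deprotonates the S-methyl group, the aryloxide leaves with sulfene and the amine captures the sulfene. At −78 °C the lithium phenoxide cannot open the cis ring through a quinone methide, which is why a mesylate is used instead of a sulfonate that needs hot alkali; the quench at −78 °C also returns any ring B position metalated next to bromine.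

Step 12
Reactants: 18 the ring A phenol
Product: 19 (2R,3R)-2-[4-(benzyloxy)-3-methoxyphenyl]-5-bromo-3-{[(TBS)oxy]methyl}-7-methoxy-2,3-dihydro-1-benzofuran
Conditions: BnBr, Cs2CO3, DMF, 0 °C
Reagents that add atoms: benzyl bromide, BrCc1ccccc1
Why: Williamson benzylation, fast at 0 °C so that the phenoxide is short-lived; the benzyl ether tolerates the organolithium, Grignard and hydride steps ahead and leaves at the end under neutral hydrogenolysis.

Step 13
Reactants: 19 the aryl bromide
Product: 21 (2R,3R)-2-[4-(benzyloxy)-3-methoxyphenyl]-3-{[(TBS)oxy]methyl}-7-methoxy-2,3-dihydro-1-benzofuran-5-carbaldehyde, via aryllithium 20 (not isolated)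
Conditions: n-BuLi, THF, −78 °C; then DMF, −78 → 0 °C; H2O
Reagents that add atoms: n-butyllithium, [Li]CCCC (lithium is present in 20 only); N,N-dimethylformamide, CN(C)C=O
Why: Bromine–lithium exchange outruns any deprotonation at −78 °C, and Bouveault formylation of the aryllithium with DMF gives the aldehyde; neither ring stereocentre is acidic enough to be touched.

Step 14
Reactants: 22 [(tert-butyldimethylsilyl)oxy]acetaldehyde; 23 methyl acrylate
Product: 24 methyl 4-[(TBS)oxy]-3-hydroxy-2-methylidenebutanoate (racemic)
Conditions: 1,4-diazabicyclo[2.2.2]octane (20 mol %), 1,4-dioxane/H2O, rt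
Reagents that add atoms: none
Why: Morita–Baylis–Hillman reaction; α-oxygenated aldehydes are among the fastest acceptors, and the carbinol centre is racemic without consequence because it is erased in step 16.

Step 15
Reactants: 24 the Morita–Baylis–Hillman adduct
Product: 25 methyl 3-acetoxy-4-[(TBS)oxy]-2-methylidenebutanoate (racemic)
Conditions: Ac2O, pyridine, 4-(dimethylamino)pyridine (cat.), CH2Cl2, 0 °C
Reagents that add atoms: acetic anhydride, CC(=O)OC(C)=O
Why: Acetylation of the secondary allylic alcohol provides the leaving group for the allylic substitution.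

Step 16
Reactants: 25 the allylic acetate
Product: 26 methyl (2E)-4-[(TBS)oxy]-2-[(4,4,5,5-tetramethyl-1,3,2-dioxaborolan-2-yl)methyl]but-2-enoate
Conditions: B2pin2, CuCl (10 mol %), LiCl, KOAc, DMF, rt
Reagents that add atoms: bis(pinacolato)diboron, CC1(C)OB(OC1(C)C)B1OC(C)(C)C(C)(C)O1
Why: Copper-catalysed SN2′ borylation of a Morita–Baylis–Hillman acetate (boryl-copper conjugate addition, then loss of acetate) gives the 2-alkoxycarbonyl allylboronate. The trisubstituted alkene forms with the silyloxymethyl group trans to the ester, (E), which is the geometry that leads to the cis lactone; any (Z) isomer is removed by chromatography.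

Step 17
Reactants: 21 the aldehyde; 26 the allylboronate
Product: 28 (4R,5R)-5-(DBF)-4-{[(TBS)oxy]methyl}-3-methylideneoxolan-2-one, via homoallylic borate 27 (not isolated)
Conditions: (R)-3,3′-bis(2,4,6-triisopropylphenyl)-1,1′-binaphthyl-2,2′-diyl hydrogen phosphate (10 mol %), 4 Å molecular sieves, toluene, 0 °C → rt; then pyridinium p-toluenesulfonate (cat.), CH2Cl2, rt
Reagents that add atoms: none
Why: Brønsted-acid-catalysed allylboration through a closed six-membered chair, the reaction type established for allyl and crotyl pinacol boronates with aryl aldehydes; ester-substituted boronates of this kind are known to respond to Brønsted acid activation. The silyloxymethyl group, cis to the CH2–B carbon, sits axial and gives the syn adduct, and the chiral acid selects the Re face so that C2 is (R) and C3 (R); lactonisation then gives the cis lactone. The weak acids used do not ionise the benzylic C2–O bond, which stronger acids would equilibrate to the trans lactone.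

Step 18
Reactants: 28 the cis α-methylene lactone; 29 1-(benzyloxy)-4-bromo-2-methoxybenzene
Product: 32 (3S,4R,5R)-3-{[4-(benzyloxy)-3-methoxyphenyl]methyl}-5-(DBF)-3-hydroxy-4-{[(TBS)oxy]methyl}oxolan-2-one, via aryl Grignard reagent 30 (not isolated), via bromomagnesium enolate 31 (not isolated)
Conditions: 29, Mg, THF, rt (gives 30); CuBr·SMe2 (10 mol %), 28, THF, −78 → −40 °C; then 2-(phenylsulfonyl)-3-phenyloxaziridine, −78 °C; H2O
Reagents that add atoms: magnesium, [Mg] (present in 30 and 31 only); 2-(phenylsulfonyl)-3-phenyloxaziridine, O=S(=O)(c1ccccc1)N1OC1c1ccccc1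
Why: Copper-catalysed 1,4-addition of the aryl Grignard reagent to the exocyclic acrylate forms the C7''–aryl bond and a magnesium enolate. Davis hydroxylation by the N-sulfonyloxaziridine then occurs on the face opposite the cis C2-aryl and C3-silyloxymethyl groups, so C4 is set as (S) with the hydroxyl trans and the benzyl group cis to both.

Step 19
Reactants: 32 the α-hydroxy lactone
Product: 33 (2S,3R,4R)-2-{[4-(benzyloxy)-3-methoxyphenyl]methyl}-4-(DBF)-3-{[(TBS)oxy]methyl}butane-1,2,4-triol
Conditions: LiBH4, THF, 0 °C → rt
Reagents that add atoms: none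
Why: Hydride reduction of the lactone to the 1,4-diol (here a triol with the tertiary hydroxyl); silyl and benzyl ethers are inert and no stereocentre is involved.

Step 20
Reactants: 33 the triol
Product: 35 (3S,4R,5R)-3-{[4-(benzyloxy)-3-methoxyphenyl]methyl}-5-(DBF)-4-{[(TBS)oxy]methyl}oxolan-3-ol, via primary tosylate 34 (not isolated)
Conditions: TsCl, Et3N, 4-(dimethylamino)pyridine (cat.), CH2Cl2, 0 °C; then KOt-Bu, THF, 0 °C
Reagents that add atoms: p-toluenesulfonyl chloride, Cc1ccc(cc1)S(Cl)(=O)=O (present in 34 only)
Why: The primary hydroxyl is sulfonylated in preference to the hindered benzylic and the tertiary hydroxyl, and the C2 alkoxide closes the oxolane by intramolecular Williamson displacement at C5 (5-exo-tet). Because neither the C2–O nor the C4–O bond is broken, the cis 2,3-relationship and the C4 configuration are retained.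

Step 21
Reactants: 35 the bis(silyl ether)
Product: 36 (3S,4R,5R)-3-{[4-(benzyloxy)-3-methoxyphenyl]methyl}-5-[(2R,3R)-2-[4-(benzyloxy)-3-methoxyphenyl]-3-(hydroxymethyl)-7-methoxy-2,3-dihydro-1-benzofuran-5-yl]-4-(hydroxymethyl)oxolan-3-ol
Conditions: n-Bu4NF, THF, 0 °C → rt
Reagents that add atoms: none
Why: Fluoride-mediated desilylation of both primary silyl ethers; the phenols are still benzylated, so the basic fluoride cannot generate a phenoxide para to C2'.

Step 22
Reactants: 36 the bis(benzyl ether)
Product: 37 (3S,4R,5R)-5-[(2R,3R)-2-(4-hydroxy-3-methoxyphenyl)-3-(hydroxymethyl)-7-methoxy-2,3-dihydro-1-benzofuran-5-yl]-3-[(4-hydroxy-3-methoxyphenyl)methyl]-4-(hydroxymethyl)oxolan-3-ol (target)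
Conditions: H2 (1 atm), Pd on carbon (10 wt %), EtOAc/MeOH, rt
Reagents that add atoms: none
Why: Catalytic hydrogenolysis of the two aryl benzyl ethers under neutral conditions; O-benzyl phenols cleave much faster than the cyclic benzylic C–O bonds at C2 and C2', and the absence of acid or base keeps both cis rings intact.

## Compound list

1 | 5-bromo-2-hydroxy-3-methoxybenzaldehyde | COc1cc(Br)cc(C=O)c1O | starting material
2 | 5-bromo-3-methoxy-2-(prop-2-en-1-yloxy)benzaldehyde | COc1cc(Br)cc(C=O)c1OCC=C | intermediate
3 | 5-bromo-1-methoxy-3-(2-methoxyethenyl)-2-(prop-2-en-1-yloxy)benzene (E/Z mixture) | COC=Cc1cc(Br)cc(OC)c1OCC=C | intermediate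
4 | 2-[5-bromo-3-methoxy-2-(prop-2-en-1-yloxy)phenyl]acetaldehyde | COc1cc(Br)cc(CC=O)c1OCC=C | intermediate (not isolated)
5 | 2-[5-bromo-3-methoxy-2-(prop-2-en-1-yloxy)phenyl]acetic acid | COc1cc(Br)cc(CC(=O)O)c1OCC=C | intermediate
6 | (4S)-4-benzyl-1,3-oxazolidin-2-one | O=C1N[C@@H](Cc2ccccc2)CO1 | starting material
7 | mixed anhydride of 5 with pivalic acid | COc1cc(Br)cc(CC(=O)OC(=O)C(C)(C)C)c1OCC=C | intermediate (not isolated)
8 | (4S)-4-benzyl-3-{[5-bromo-3-methoxy-2-(prop-2-en-1-yloxy)phenyl]acetyl}-1,3-oxazolidin-2-one | COc1cc(Br)cc(CC(=O)N2[C@@H](Cc3ccccc3)COC2=O)c1OCC=C | intermediate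
9 | vanillin | COc1cc(C=O)ccc1O | starting material
10 | 4-formyl-2-methoxyphenyl methanesulfonate | COc1cc(C=O)ccc1OS(C)(=O)=O | intermediate
11 | dibutylboron (Z)-enolate of 8 | CCCCB(CCCC)O/C(=C\c1cc(Br)cc(OC)c1OCC=C)N1[C@@H](Cc2ccccc2)COC1=O | intermediate (not isolated)
12 | (4S)-4-benzyl-3-{(2S,3S)-2-[5-bromo-3-methoxy-2-(prop-2-en-1-yloxy)phenyl]-3-hydroxy-3-[3-methoxy-4-(methanesulfonyloxy)phenyl]propanoyl}-1,3-oxazolidin-2-one | COc1cc(Br)cc([C@H](C(=O)N2[C@@H](Cc3ccccc3)COC2=O)[C@H](O)c2ccc(OS(C)(=O)=O)c(OC)c2)c1OCC=C | intermediate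
13 | 4-{(1S,2R)-2-[5-bromo-3-methoxy-2-(prop-2-en-1-yloxy)phenyl]-1,3-dihydroxypropyl}-2-methoxyphenyl methanesulfonate | COc1cc(Br)cc([C@H](CO)[C@H](O)c2ccc(OS(C)(=O)=O)c(OC)c2)c1OCC=C | intermediate
14 | 4-{(1S,2R)-2-[5-bromo-3-methoxy-2-(prop-2-en-1-yloxy)phenyl]-3-[(TBS)oxy]-1-hydroxypropyl}-2-methoxyphenyl methanesulfonate | COc1cc(Br)cc([C@H](CO[Si](C)(C)C(C)(C)C)[C@H](O)c2ccc(OS(C)(=O)=O)c(OC)c2)c1OCC=C | intermediate
15 | 4-{(1S,2R)-2-(5-bromo-2-hydroxy-3-methoxyphenyl)-3-[(TBS)oxy]-1-hydroxypropyl}-2-methoxyphenyl methanesulfonate | COc1cc(Br)cc([C@H](CO[Si](C)(C)C(C)(C)C)[C@H](O)c2ccc(OS(C)(=O)=O)c(OC)c2)c1O | intermediate (precursor of the key step)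
16 | alkoxyphosphonium phenoxide from 15 | COc1cc(Br)cc([C@H](CO[Si](C)(C)C(C)(C)C)[C@H](O[P+](c2ccccc2)(c2ccccc2)c2ccccc2)c2ccc(OS(C)(=O)=O)c(OC)c2)c1[O-] | intermediate (not isolated)
17 | 4-[(2R,3R)-5-bromo-3-{[(TBS)oxy]methyl}-7-methoxy-2,3-dihydro-1-benzofuran-2-yl]-2-methoxyphenyl methanesulfonate | Brc1cc(OC)c2c(c1)[C@H](CO[Si](C)(C)C(C)(C)C)[C@H](c1ccc(OS(C)(=O)=O)c(OC)c1)O2 | intermediate (product of the key step)
18 | 4-[(2R,3R)-5-bromo-3-{[(TBS)oxy]methyl}-7-methoxy-2,3-dihydro-1-benzofuran-2-yl]-2-methoxyphenol | Brc1cc(OC)c2c(c1)[C@H](CO[Si](C)(C)C(C)(C)C)[C@H](c1ccc(O)c(OC)c1)O2 | intermediate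
19 | (2R,3R)-2-[4-(benzyloxy)-3-methoxyphenyl]-5-bromo-3-{[(TBS)oxy]methyl}-7-methoxy-2,3-dihydro-1-benzofuran | Brc1cc(OC)c2c(c1)[C@H](CO[Si](C)(C)C(C)(C)C)[C@H](c1ccc(OCc3ccccc3)c(OC)c1)O2 | intermediate
20 | 5-lithio derivative of 19 | [Li]c1cc(OC)c2c(c1)[C@H](CO[Si](C)(C)C(C)(C)C)[C@H](c1ccc(OCc3ccccc3)c(OC)c1)O2 | intermediate (not isolated)
21 | (2R,3R)-2-[4-(benzyloxy)-3-methoxyphenyl]-3-{[(TBS)oxy]methyl}-7-methoxy-2,3-dihydro-1-benzofuran-5-carbaldehyde | O=Cc1cc(OC)c2c(c1)[C@H](CO[Si](C)(C)C(C)(C)C)[C@H](c1ccc(OCc3ccccc3)c(OC)c1)O2 | intermediate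
22 | [(tert-butyldimethylsilyl)oxy]acetaldehyde | O=CCO[Si](C)(C)C(C)(C)C | starting material
23 | methyl acrylate | C=CC(=O)OC | starting material
24 | methyl 4-[(TBS)oxy]-3-hydroxy-2-methylidenebutanoate (racemic) | C=C(C(=O)OC)C(O)CO[Si](C)(C)C(C)(C)C | intermediate
25 | methyl 3-acetoxy-4-[(TBS)oxy]-2-methylidenebutanoate (racemic) | C=C(C(=O)OC)C(OC(C)=O)CO[Si](C)(C)C(C)(C)C | intermediate
26 | methyl (2E)-4-[(TBS)oxy]-2-[(4,4,5,5-tetramethyl-1,3,2-dioxaborolan-2-yl)methyl]but-2-enoate | COC(=O)/C(CB1OC(C)(C)C(C)(C)O1)=C/CO[Si](C)(C)C(C)(C)C | intermediate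
27 | methyl (3R,4R)-4-(DBF)-4-[(4,4,5,5-tetramethyl-1,3,2-dioxaborolan-2-yl)oxy]-3-{[(TBS)oxy]methyl}-2-methylidenebutanoate | C=C(C(=O)OC)[C@H](CO[Si](C)(C)C(C)(C)C)[C@@H](OB1OC(C)(C)C(C)(C)O1)c1cc(OC)c2c(c1)[C@H](CO[Si](C)(C)C(C)(C)C)[C@H](c1ccc(OCc3ccccc3)c(OC)c1)O2 | intermediate (not isolated)
28 | (4R,5R)-5-(DBF)-4-{[(TBS)oxy]methyl}-3-methylideneoxolan-2-one | C=C1C(=O)O[C@@H](c2cc(OC)c3c(c2)[C@H](CO[Si](C)(C)C(C)(C)C)[C@H](c2ccc(OCc4ccccc4)c(OC)c2)O3)[C@H]1CO[Si](C)(C)C(C)(C)C | intermediate
29 | 1-(benzyloxy)-4-bromo-2-methoxybenzene | COc1cc(Br)ccc1OCc1ccccc1 | starting material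
30 | [4-(benzyloxy)-3-methoxyphenyl]magnesium bromide | COc1cc([Mg]Br)ccc1OCc1ccccc1 | intermediate (not isolated)
31 | bromomagnesium enolate of the α-benzyl lactone | COc1cc(CC2=C(O[Mg]Br)O[C@@H](c3cc(OC)c4c(c3)[C@H](CO[Si](C)(C)C(C)(C)C)[C@H](c3ccc(OCc5ccccc5)c(OC)c3)O4)[C@H]2CO[Si](C)(C)C(C)(C)C)ccc1OCc1ccccc1 | intermediate (not isolated)
32 | (3S,4R,5R)-3-{[4-(benzyloxy)-3-methoxyphenyl]methyl}-5-(DBF)-3-hydroxy-4-{[(TBS)oxy]methyl}oxolan-2-one | COc1cc(C[C@@]2(O)C(=O)O[C@@H](c3cc(OC)c4c(c3)[C@H](CO[Si](C)(C)C(C)(C)C)[C@H](c3ccc(OCc5ccccc5)c(OC)c3)O4)[C@H]2CO[Si](C)(C)C(C)(C)C)ccc1OCc1ccccc1 | intermediate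
33 | (2S,3R,4R)-2-{[4-(benzyloxy)-3-methoxyphenyl]methyl}-4-(DBF)-3-{[(TBS)oxy]methyl}butane-1,2,4-triol | COc1cc(C[C@@](O)(CO)[C@H](CO[Si](C)(C)C(C)(C)C)[C@@H](O)c2cc(OC)c3c(c2)[C@H](CO[Si](C)(C)C(C)(C)C)[C@H](c2ccc(OCc4ccccc4)c(OC)c2)O3)ccc1OCc1ccccc1 | intermediate
34 | 1-O-(p-toluenesulfonate) of 33 | COc1cc(C[C@@](O)(COS(=O)(=O)c2ccc(C)cc2)[C@H](CO[Si](C)(C)C(C)(C)C)[C@@H](O)c2cc(OC)c3c(c2)[C@H](CO[Si](C)(C)C(C)(C)C)[C@H](c2ccc(OCc4ccccc4)c(OC)c2)O3)ccc1OCc1ccccc1 | intermediate (not isolated)
35 | (3S,4R,5R)-3-{[4-(benzyloxy)-3-methoxyphenyl]methyl}-5-(DBF)-4-{[(TBS)oxy]methyl}oxolan-3-ol | COc1cc(C[C@@]2(O)CO[C@@H](c3cc(OC)c4c(c3)[C@H](CO[Si](C)(C)C(C)(C)C)[C@H](c3ccc(OCc5ccccc5)c(OC)c3)O4)[C@H]2CO[Si](C)(C)C(C)(C)C)ccc1OCc1ccccc1 | intermediate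
36 | (3S,4R,5R)-3-{[4-(benzyloxy)-3-methoxyphenyl]methyl}-5-[(2R,3R)-2-[4-(benzyloxy)-3-methoxyphenyl]-3-(hydroxymethyl)-7-methoxy-2,3-dihydro-1-benzofuran-5-yl]-4-(hydroxymethyl)oxolan-3-ol | COc1cc(C[C@@]2(O)CO[C@@H](c3cc(OC)c4c(c3)[C@H](CO)[C@H](c3ccc(OCc5ccccc5)c(OC)c3)O4)[C@H]2CO)ccc1OCc1ccccc1 | intermediate
37 | (3S,4R,5R)-5-[(2R,3R)-2-(4-hydroxy-3-methoxyphenyl)-3-(hydroxymethyl)-7-methoxy-2,3-dihydro-1-benzofuran-5-yl]-3-[(4-hydroxy-3-methoxyphenyl)methyl]-4-(hydroxymethyl)oxolan-3-ol | COc1cc(C[C@@]2(O)CO[C@@H](c3cc(OC)c4c(c3)[C@H](CO)[C@H](c3ccc(O)c(OC)c3)O4)[C@H]2CO)ccc1O | target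

## Step count and least certain steps

Total: 22 steps. Longest linear sequence: 18 steps (1 → 2 → 3 → 5 → 8 → 12 → 13 → 14 → 15 → 17 → 18 → 19 → 21 → 28 → 32 → 33 → 35 → 36 → 37). Side branches: step 5 (one step) and steps 14–16 (three steps).

Step 10 (key step). The most likely failure is loss of stereospecificity. The alkoxyphosphonium group sits on a benzylic carbon next to a benzylic C–H, so ionisation before the phenoxide attacks (leading to the trans ring) or elimination across C2'–C3' can compete. Fallback: set out from 15 and separate activation from ring closure. Selective silylation of the phenol (TBSCl, imidazole, DMF) gives the aryl silyl ether F1. Ms2O and Et3N in CH2Cl2 at −20 °C convert the benzylic hydroxyl with retention into the benzylic methanesulfonate F2. CsF in DMF at 0 °C then frees the phenoxide, which displaces the sulfonate with inversion in an intramolecular Williamson reaction; the route is rejoined at 17.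

Step 17. The ester group lowers the nucleophilicity of the boronate and the aldehyde is electron-rich. Allyl transfer may therefore be slow, the temperature needed may erode the facial selectivity imposed by the catalyst, and prolonged acid contact during lactonisation could equilibrate C2. Fallback: set out from 21 and 26 without catalyst (toluene, 60–80 °C). This known, stereospecific thermal addition still gives only syn adducts, namely 27 together with the diastereomeric homoallylic borate F3. After lactonisation these become 28 and the (4S,5S)-configured cis lactone F4, which are diastereomers because the dihydrobenzofuran is enantiopure. They are separated by chromatography and the route is rejoined at 28.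

Step 18. Oxygen transfer to a magnesium enolate can be incomplete: the enolate may react sluggishly with the oxaziridine, add to the sulfonimine that the oxaziridine releases, or simply be protonated on work-up. Fallback: set out from 28 and reverse the order of bond formation. Nucleophilic epoxidation of the acrylate (t-BuOOLi, THF, −20 °C) on the face away from the two cis substituents gives the spiro epoxide F5. Opening at its unhindered CH2 by the aryl cuprate made from 30 and CuI (THF, −40 °C) forms the C7''–aryl bond and leaves the tertiary alkoxide; the route is rejoined at 32.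

Step 20. Two processes threaten: sulfonylation of the benzylic instead of the primary hydroxyl, and base-induced migration of the silyl group from the C3 CH2O to a neighbouring alkoxide. Prior attack of the tertiary alkoxide on C5 is harmless, because the C2 oxygen reopens that three-membered ether at the same carbon. Fallback: set out from 32 and avoid the triol altogether. i-Bu2AlH (CH2Cl2, −78 °C) reduces the lactone to the lactol F6, and Et3SiH with BF3·OEt2 at −78 °C removes the anomeric hydroxyl through the cyclic oxocarbenium ion without opening the ring; the route is rejoined at 35, bypassing 33 and 34.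

## Further compounds

F1 | step 10 | 4-{(1S,2R)-2-{5-bromo-2-[(TBS)oxy]-3-methoxyphenyl}-3-[(TBS)oxy]-1-hydroxypropyl}-2-methoxyphenyl methanesulfonate | COc1cc(Br)cc([C@H](CO[Si](C)(C)C(C)(C)C)[C@H](O)c2ccc(OS(C)(=O)=O)c(OC)c2)c1O[Si](C)(C)C(C)(C)C
F2 | step 10 | 4-{(1S,2R)-2-{5-bromo-2-[(TBS)oxy]-3-methoxyphenyl}-3-[(TBS)oxy]-1-[(methanesulfonyl)oxy]propyl}-2-methoxyphenyl methanesulfonate | COc1cc(Br)cc([C@H](CO[Si](C)(C)C(C)(C)C)[C@H](OS(C)(=O)=O)c2ccc(OS(C)(=O)=O)c(OC)c2)c1O[Si](C)(C)C(C)(C)C
F3 | step 17 | methyl (3S,4S)-4-(DBF)-4-[(4,4,5,5-tetramethyl-1,3,2-dioxaborolan-2-yl)oxy]-3-{[(TBS)oxy]methyl}-2-methylidenebutanoate | C=C(C(=O)OC)[C@@H](CO[Si](C)(C)C(C)(C)C)[C@H](OB1OC(C)(C)C(C)(C)O1)c1cc(OC)c2c(c1)[C@H](CO[Si](C)(C)C(C)(C)C)[C@H](c1ccc(OCc3ccccc3)c(OC)c1)O2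
F4 | step 17 | (4S,5S)-5-(DBF)-4-{[(TBS)oxy]methyl}-3-methylideneoxolan-2-one | C=C1C(=O)O[C@H](c2cc(OC)c3c(c2)[C@H](CO[Si](C)(C)C(C)(C)C)[C@H](c2ccc(OCc4ccccc4)c(OC)c2)O3)[C@@H]1CO[Si](C)(C)C(C)(C)C
F5 | step 18 | (3R,6R,7R)-6-(DBF)-7-{[(TBS)oxy]methyl}-1,5-dioxaspiro[2.4]heptan-4-one | O1C[C@]12C(=O)O[C@@H](c3cc(OC)c4c(c3)[C@H](CO[Si](C)(C)C(C)(C)C)[C@H](c3ccc(OCc5ccccc5)c(OC)c3)O4)[C@H]2CO[Si](C)(C)C(C)(C)C
F6 | step 20 | (3S,4R,5R)-3-{[4-(benzyloxy)-3-methoxyphenyl]methyl}-5-(DBF)-4-{[(TBS)oxy]methyl}oxolane-2,3-diol (mixture of anomers) | COc1cc(C[C@@]2(O)C(O)O[C@@H](c3cc(OC)c4c(c3)[C@H](CO[Si](C)(C)C(C)(C)C)[C@H](c3ccc(OCc5ccccc5)c(OC)c3)O4)[C@H]2CO[Si](C)(C)C(C)(C)C)ccc1OCc1ccccc1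
A1 | alternative 1 | (4R,5R)-5-(DBF)-4-{[(TBS)oxy]methyl}-3-methylideneoxolan-2-one (identical with 28) | C=C1C(=O)O[C@@H](c2cc(OC)c3c(c2)[C@H](CO[Si](C)(C)C(C)(C)C)[C@H](c2ccc(OCc4ccccc4)c(OC)c2)O3)[C@H]1CO[Si](C)(C)C(C)(C)C
A2 | alternative 1 | (3S,4R,5R)-3-{[4-(benzyloxy)-3-methoxyphenyl]methyl}-5-(DBF)-3-hydroxy-4-{[(TBS)oxy]methyl}oxolan-2-one (identical with 32) | COc1cc(C[C@@]2(O)C(=O)O[C@@H](c3cc(OC)c4c(c3)[C@H](CO[Si](C)(C)C(C)(C)C)[C@H](c3ccc(OCc5ccccc5)c(OC)c3)O4)[C@H]2CO[Si](C)(C)C(C)(C)C)ccc1OCc1ccccc1
A3 | alternative 2 | methyl 2-diazo-2-{2-{[4-(benzyloxy)-3-methoxyphenyl]methoxy}-5-[(2R,3R,4S)-4-{[4-(benzyloxy)-3-methoxyphenyl]methyl}-3-{[(TBS)oxy]methyl}-4-[(triethylsilyl)oxy]oxolan-2-yl]-3-methoxyphenyl}acetate | COc1cc(C[C@@]2(O[Si](CC)(CC)CC)CO[C@@H](c3cc(OC)c(OCc4ccc(OCc5ccccc5)c(OC)c4)c(C(=[N+]=[N-])C(=O)OC)c3)[C@H]2CO[Si](C)(C)C(C)(C)C)ccc1OCc1ccccc1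
A4 | alternative 2 | methyl (2R,3S)-2-[4-(benzyloxy)-3-methoxyphenyl]-5-[(2R,3R,4S)-4-{[4-(benzyloxy)-3-methoxyphenyl]methyl}-3-{[(TBS)oxy]methyl}-4-[(triethylsilyl)oxy]oxolan-2-yl]-7-methoxy-2,3-dihydro-1-benzofuran-3-carboxylate (cis) | COc1cc(C[C@@]2(O[Si](CC)(CC)CC)CO[C@@H](c3cc(OC)c4c(c3)[C@H](C(=O)OC)[C@H](c3ccc(OCc5ccccc5)c(OC)c3)O4)[C@H]2CO[Si](C)(C)C(C)(C)C)ccc1OCc1ccccc1
A5 | alternative 3 | (2S)-2-[4-(benzyloxy)-3-methoxyphenyl]-6-bromo-3-diazo-8-methoxy-2,3-dihydro-4H-chromen-4-one | COc1cc(Br)cc2c1O[C@@H](c1ccc(OCc3ccccc3)c(OC)c1)C(=[N+]=[N-])C2=O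
A6 | alternative 3 | methyl (2R,3S)-2-[4-(benzyloxy)-3-methoxyphenyl]-5-bromo-7-methoxy-2,3-dihydro-1-benzofuran-3-carboxylate (cis) | Brc1cc(OC)c2c(c1)[C@H](C(=O)OC)[C@H](c1ccc(OCc3ccccc3)c(OC)c1)O2
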